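The route rests on disconnecting the cycloheptanone bond between C7 (ring-fusion CH, β-carbon of the lactone) and C8 (ring CH2 next to the C9 ketone). C9=O and the lactone carbonyl are 1,5-related, and the exocyclic methylene is read as the trace of an allylic leaving group. The key step is therefore an intramolecular conjugate addition–elimination (SN2′): a tert-butyl β-keto ester enolate attacks the β-carbon of an intact 3-(phenylsulfonylmethyl)butenolide, closing the seven-membered ring, fixing the cis ring fusion and unveiling the α-methylene lactone at once. The precursor is a γ-substituted butenolide whose side chain already carries the three remaining stereocentres and is attached by a vinylogous Mukaiyama aldol reaction.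

Key step: step 15

Labels used in the text (target 23 and the corresponding atoms of all intermediates): cycloheptane atoms C1 (carbinol C), C5 (CH–O-acyl), C6 (lactone O–CH), C7 (ring-fusion CH), C8 (CH2), C9 (C=O), C10 (CHMe); C11, C12 and C13 are the lactone α-carbon, carbonyl carbon and exocyclic CH2; C2′ is the side-chain carbonyl carbon. Compound names use systematic locants.

Assumption: enantiopure lactone 1 is taken as a purchasable building block; the C2′ carbinol centre made in step 4 is drawn as the epimer expected from chelation control, and its configuration is erased in step 17.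

Step 1
Reactants: 1 (R)-4-methyldihydrofuran-2(3H)-one
Product: 3 (R)-4-methyl-3-methylidenedihydrofuran-2(3H)-one, via sodium formyl-lactone enolate 2 (not isolated)
Conditions: NaH, HCO2Et, Et2O, 0 °C → rt; then (CH2O)n, THF, reflux
Reagents that add atoms: formaldehyde (used as paraformaldehyde), C=O
Why: Claisen formylation gives the α-formyl lactone enolate, which adds to formaldehyde (aldol), transfers the formyl group to oxygen and loses formate (α-methylenation of a lactone through its α-formyl derivative); the C10 stereocentre is not touched.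

Step 2
Reactants: 3 (R)-4-methyl-3-methylidenedihydrofuran-2(3H)-one
Product: 4 (3S,4S)-3-hydroxy-3-(hydroxymethyl)-4-methyldihydrofuran-2(3H)-one
Conditions: OsO4 (cat.), NMO, acetone/H2O, 0 °C → rt
Reagents that add atoms: N-methylmorpholine N-oxide, C[N+]1([O-])CCOCC1; water, O
Why: Upjohn dihydroxylation, in which OsO4 should add to the exocyclic alkene on the ring face opposite to the adjacent methyl group, so that the new tertiary hydroxyl (C1) is trans to the C10 methyl.

Step 3
Reactants: 4 (3S,4S)-3-hydroxy-3-(hydroxymethyl)-4-methyldihydrofuran-2(3H)-one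
Product: 5 (3S,4S)-3-[(tert-butyldimethylsilyloxy)methyl]-3-hydroxy-4-methyldihydrofuran-2(3H)-one
Conditions: TBSCl, imidazole, CH2Cl2, 0 °C
Reagents that add atoms: tert-butyldimethylsilyl chloride, CC(C)(C)[Si](C)(C)Cl
Why: Silyl ether formation is selective for the primary hydroxyl (C5–OH) over the hindered tertiary α-hydroxy lactone alcohol.

Step 4
Reactants: 5 (3S,4S)-3-[(tert-butyldimethylsilyloxy)methyl]-3-hydroxy-4-methyldihydrofuran-2(3H)-one
Product: 7 (2S,3S,4R,5Z)-3-[(tert-butyldimethylsilyloxy)methyl]-2-methylhept-5-ene-1,3,4-triol, via lactol 6 (not isolated)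
Conditions: i-Bu2AlH, CH2Cl2, −78 °C; then (Z)-MeCH=CHLi (from (Z)-1-bromopropene, t-BuLi, Et2O, −78 °C), −78 → −20 °C; aq. KNaC4H4O6
Reagents that add atoms: (Z)-prop-1-enyllithium, C/C=C\[Li]
Why: One-pot reductive alkenylation of a lactone: the aluminium lactolate releases the α-alkoxido aldehyde on warming, the configurationally stable (Z)-alkenyllithium adds to it, and chelation-controlled attack from the side of the smaller CH2OTBS arm should favour the drawn C2′ epimer.

Step 5
Reactants: 7 (2S,3S,4R,5Z)-3-[(tert-butyldimethylsilyloxy)methyl]-2-methylhept-5-ene-1,3,4-triol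
Product: 8 (2S)-2-{(4S,5R)-4-[(tert-butyldimethylsilyloxy)methyl]-2,2-dimethyl-5-[(Z)-prop-1-enyl]-1,3-dioxolan-4-yl}propan-1-ol
Conditions: Me2C(OMe)2, PPTS (cat.), CH2Cl2, 0 °C → rt
Reagents that add atoms: 2,2-dimethoxypropane, COC(C)(C)OC
Why: Acetonide formation should select the vicinal tertiary/secondary diol (five-membered dioxolane) over the 1,3-related primary hydroxyl, whose dioxane would carry an axial substituent, and so leaves the C9 alcohol free.

Step 6
Reactants: 8 (2S)-2-{(4S,5R)-4-[(tert-butyldimethylsilyloxy)methyl]-2,2-dimethyl-5-[(Z)-prop-1-enyl]-1,3-dioxolan-4-yl}propan-1-ol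
Product: 9 (2R)-2-{(4S,5R)-4-[(tert-butyldimethylsilyloxy)methyl]-2,2-dimethyl-5-[(Z)-prop-1-enyl]-1,3-dioxolan-4-yl}propanal
Conditions: Dess–Martin periodinane, NaHCO3, CH2Cl2, 0 °C → rt
Reagents that add atoms: none
Why: Dess–Martin oxidation of the primary alcohol under buffered conditions should give the aldehyde without epimerising the adjacent C10 centre.

Step 7
Reactants: 9 (2R)-2-{(4S,5R)-4-[(tert-butyldimethylsilyloxy)methyl]-2,2-dimethyl-5-[(Z)-prop-1-enyl]-1,3-dioxolan-4-yl}propanal
Product: 10 tert-butyl (4R)-4-{(4S,5R)-4-[(tert-butyldimethylsilyloxy)methyl]-2,2-dimethyl-5-[(Z)-prop-1-enyl]-1,3-dioxolan-4-yl}-3-oxopentanoate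
Conditions: N2CHCO2t-Bu, SnCl2 (cat.), CH2Cl2, rt
Reagents that add atoms: tert-butyl diazoacetate, CC(C)(C)OC(=O)C=[N+]=[N-]
Why: Roskamp reaction: SnCl2 activates the aldehyde for addition of the diazo ester, and 1,2-hydride shift with loss of N2 gives the β-keto ester (C8, C9) while leaving C10 untouched.

Step 8
Reactants: 10 tert-butyl (4R)-4-{(4S,5R)-4-[(tert-butyldimethylsilyloxy)methyl]-2,2-dimethyl-5-[(Z)-prop-1-enyl]-1,3-dioxolan-4-yl}-3-oxopentanoate
Product: 11 tert-butyl (4R)-4-{(4S,5R)-4-(hydroxymethyl)-2,2-dimethyl-5-[(Z)-prop-1-enyl]-1,3-dioxolan-4-yl}-3-oxopentanoate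
Conditions: Bu4NF, AcOH, THF, 0 °C → rt
Reagents that add atoms: none
Why: Buffered fluoride desilylation frees the C5 alcohol; acid-free conditions keep the γ-hydroxy ketone from dehydrating through its cyclic hemiketal, and the alcohol is oxidised directly.

Step 9
Reactants: 11 tert-butyl (4R)-4-{(4S,5R)-4-(hydroxymethyl)-2,2-dimethyl-5-[(Z)-prop-1-enyl]-1,3-dioxolan-4-yl}-3-oxopentanoate
Product: 12 tert-butyl (4R)-4-{(4R,5R)-4-formyl-2,2-dimethyl-5-[(Z)-prop-1-enyl]-1,3-dioxolan-4-yl}-3-oxopentanoate
Conditions: Dess–Martin periodinane, NaHCO3, CH2Cl2, 0 °C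
Reagents that add atoms: none
Why: Dess–Martin oxidation gives the non-enolisable α-alkoxy aldehyde; aldol closure of the keto ester onto it would have to go through the stereoelectronically disfavoured 5-(enolendo)-exo-trig mode.

Step 10
Reactants: 13 3-methylidenedihydrofuran-2(3H)-one
Product: 15 3-(bromomethyl)furan-2(5H)-one, via dibromolactone 14 (not isolated)
Conditions: Br2, CH2Cl2, 0 °C; then Et3N, 0 °C → rt
Reagents that add atoms: bromine, BrBr
Why: Bromination of the exocyclic alkene followed by E2 dehydrobromination toward the ring CH2 should give the conjugated endocyclic butenolide with the allylic bromide in place.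

Step 11
Reactants: 15 3-(bromomethyl)furan-2(5H)-one
Product: 16 3-[(phenylsulfonyl)methyl]furan-2(5H)-one
Conditions: PhSO2Na, DMF, rt
Reagents that add atoms: sodium benzenesulfinate, [Na+].[O-]S(=O)c1ccccc1
Why: Nucleophilic substitution of the allylic bromide by the sulfur atom of the sulfinate gives the allylic sulfone.

Step 12
Reactants: 16 3-[(phenylsulfonyl)methyl]furan-2(5H)-one
Product: 17 triisopropyl({3-[(phenylsulfonyl)methyl]furan-2-yl}oxy)silane
Conditions: i-Pr3SiOTf, Et3N, CH2Cl2, 0 °C
Reagents that add atoms: triisopropylsilyl trifluoromethanesulfonate, CC(C)[Si](C(C)C)(C(C)C)OS(=O)(=O)C(F)(F)F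
Why: Soft enolisation at the γ-CH2 (silyl triflate/amine) gives the aromatic 2-silyloxyfuran, the dienol ether needed for vinylogous aldol chemistry.

Step 13
Reactants: 12 tert-butyl (4R)-4-{(4R,5R)-4-formyl-2,2-dimethyl-5-[(Z)-prop-1-enyl]-1,3-dioxolan-4-yl}-3-oxopentanoate; 17 triisopropyl({3-[(phenylsulfonyl)methyl]furan-2-yl}oxy)silane
Product: 18 tert-butyl (4R)-4-{(4S,5R)-4-[(S)-hydroxy{(2R)-5-oxo-4-[(phenylsulfonyl)methyl]-2,5-dihydrofuran-2-yl}methyl]-2,2-dimethyl-5-[(Z)-prop-1-enyl]-1,3-dioxolan-4-yl}-3-oxopentanoate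
Conditions: BF3·OEt2, CH2Cl2, −78 °C; aq. NaHCO3
Reagents that add atoms: none
Why: Vinylogous Mukaiyama aldol reaction: the furan attacks through its free α-position and is dearomatised to the butenolide; the open transition state under a monodentate Lewis acid should give the threo C5/C6 pair, and Felkin–Anh-type attack anti to the dioxolane C–O bond, past the C10 methine and away from the ring carbon that carries the syn propenyl group, should set C5 as drawn.

Step 14
Reactants: 18 tert-butyl (4R)-4-{(4S,5R)-4-[(S)-hydroxy{(2R)-5-oxo-4-[(phenylsulfonyl)methyl]-2,5-dihydrofuran-2-yl}methyl]-2,2-dimethyl-5-[(Z)-prop-1-enyl]-1,3-dioxolan-4-yl}-3-oxopentanoate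
Product: 19 tert-butyl (4R)-4-{(4R,5R)-2,2-dimethyl-4-[(S)-(3-methylbutanoyloxy){(2R)-5-oxo-4-[(phenylsulfonyl)methyl]-2,5-dihydrofuran-2-yl}methyl]-5-[(Z)-prop-1-enyl]-1,3-dioxolan-4-yl}-3-oxopentanoate
Conditions: (i-PrCH2CO)2O, DMAP (cat.), pyridine, CH2Cl2, 0 °C
Reagents that add atoms: 3-methylbutanoic anhydride, CC(C)CC(=O)OC(=O)CC(C)C
Why: DMAP-catalysed acylation of the only free hydroxyl; the weak base pyridine at 0 °C should avoid deprotonation of the butenolide γ-position.

Step 15
Reactants: 19 tert-butyl (4R)-4-{(4R,5R)-2,2-dimethyl-4-[(S)-(3-methylbutanoyloxy){(2R)-5-oxo-4-[(phenylsulfonyl)methyl]-2,5-dihydrofuran-2-yl}methyl]-5-[(Z)-prop-1-enyl]-1,3-dioxolan-4-yl}-3-oxopentanoate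
Product: 20 O7,O1′-isopropylidene acetal of tert-butyl (3aS,6R,7R,8S,8aR)-7-hydroxy-7-[(1R,2Z)-1-hydroxybut-2-enyl]-6-methyl-3-methylidene-8-(3-methylbutanoyloxy)-2,5-dioxooctahydro-2H-cyclohepta[b]furan-4-carboxylate (epimers at the ester-bearing carbon)
Conditions: K2CO3, MeCN (0.01 M), 0 °C → rt
Reagents that add atoms: none
Why: K2CO3 deprotonates only the β-keto ester (C8–H); the stabilised enolate adds through carbon to the butenolide β-carbon C7, and the lactone enolate so formed expels benzenesulfinate from C13 (E1cB), an overall SN2′ allylic alkylation that leaves the C11=C13 double bond exocyclic. The closest known reaction type is the conjugate addition–elimination of 1,3-dicarbonyl nucleophiles to 2-(sulfonylmethyl)- and 2-(halomethyl)acrylates, here run intramolecularly. The cycloheptane closes in the 7-exo-trig mode (C8 onto C7, with C7=C11 exocyclic to the forming ring); the lactone ring is already in place and only changes from butenolide to α-methylene lactone. C7 is set by the tether: the chain is anchored at C6 and can reach the adjacent sp2 carbon only on the face that carries C5, which gives the cis ring fusion, while C8 forms as an epimer mixture that is erased by decarboxylation in step 16. The step needs deprotonation of the keto ester in preference to the butenolide γ-hydrogen and attack through carbon and not oxygen; the large acidity gap, the weak heterogeneous base at low temperature and high dilution, the soft acceptor, and a leaving group that cannot be displaced directly at C13 should secure this, and the irreversible loss of sulfinate pulls the addition forward.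

Step 16
Reactants: 20 O7,O1′-isopropylidene acetal of tert-butyl (3aS,6R,7R,8S,8aR)-7-hydroxy-7-[(1R,2Z)-1-hydroxybut-2-enyl]-6-methyl-3-methylidene-8-(3-methylbutanoyloxy)-2,5-dioxooctahydro-2H-cyclohepta[b]furan-4-carboxylate
Product: 22 (3aS,6R,7R,8S,8aR)-7-hydroxy-7-[(1R,2Z)-1-hydroxybut-2-enyl]-6-methyl-3-methylidene-2,5-dioxooctahydro-2H-cyclohepta[b]furan-8-yl 3-methylbutanoate, via β-keto acid 21 (not isolated)
Conditions: CF3CO2H, H2O, CH2Cl2, 0 °C → rt; then toluene, 60 °C
Reagents that add atoms: none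
Why: Acidolysis cleaves the tert-butyl ester (loss of isobutene) and hydrolyses the acetonide, and the β-keto acid then decarboxylates on gentle warming, which removes the C8 stereocentre.

Step 17
Reactants: 22 (3aS,6R,7R,8S,8aR)-7-hydroxy-7-[(1R,2Z)-1-hydroxybut-2-enyl]-6-methyl-3-methylidene-2,5-dioxooctahydro-2H-cyclohepta[b]furan-8-yl 3-methylbutanoate
Product: 23 (3aS,6R,7S,8S,8aR)-7-[(2Z)-but-2-enoyl]-7-hydroxy-6-methyl-3-methylidene-2,5-dioxooctahydro-2H-cyclohepta[b]furan-8-yl 3-methylbutanoate
Conditions: Dess–Martin periodinane, NaHCO3, CH2Cl2, 0 °C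
Reagents that add atoms: none
Why: Dess–Martin oxidation of the secondary allylic alcohol under buffered conditions should give the (Z)-enone without isomerisation; the tertiary alcohol cannot be oxidised.

Compound list

1 | (R)-4-methyldihydrofuran-2(3H)-one | C[C@@H]1CC(=O)OC1 | starting material
2 | sodium [(4R)-4-methyl-2-oxooxolan-3-ylidene]methanolate | C[C@@H]1C(=C[O-])C(=O)OC1.[Na+] | intermediate
3 | (R)-4-methyl-3-methylidenedihydrofuran-2(3H)-one | C[C@@H]1C(=C)C(=O)OC1 | intermediate
4 | (3S,4S)-3-hydroxy-3-(hydroxymethyl)-4-methyldihydrofuran-2(3H)-one | C[C@@H]1[C@](O)(CO)C(=O)OC1 | intermediate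
5 | (3S,4S)-3-[(tert-butyldimethylsilyloxy)methyl]-3-hydroxy-4-methyldihydrofuran-2(3H)-one | C[C@@H]1[C@](O)(CO[Si](C)(C)C(C)(C)C)C(=O)OC1 | intermediate
6 | (3S,4S)-3-[(tert-butyldimethylsilyloxy)methyl]-4-methyltetrahydrofuran-2,3-diol (lactol; both anomers) | C[C@@H]1[C@](O)(CO[Si](C)(C)C(C)(C)C)C(O)OC1 | intermediate
7 | (2S,3S,4R,5Z)-3-[(tert-butyldimethylsilyloxy)methyl]-2-methylhept-5-ene-1,3,4-triol | OC[C@H](C)[C@@](O)([C@H](O)/C=C\C)CO[Si](C)(C)C(C)(C)C | intermediate
8 | (2S)-2-{(4S,5R)-4-[(tert-butyldimethylsilyloxy)methyl]-2,2-dimethyl-5-[(Z)-prop-1-enyl]-1,3-dioxolan-4-yl}propan-1-ol | OC[C@H](C)[C@@](OC(C)(C)O1)([C@H]1/C=C\C)CO[Si](C)(C)C(C)(C)C | intermediate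
9 | (2R)-2-{(4S,5R)-4-[(tert-butyldimethylsilyloxy)methyl]-2,2-dimethyl-5-[(Z)-prop-1-enyl]-1,3-dioxolan-4-yl}propanal | O=C[C@H](C)[C@@](OC(C)(C)O1)([C@H]1/C=C\C)CO[Si](C)(C)C(C)(C)C | intermediate
10 | tert-butyl (4R)-4-{(4S,5R)-4-[(tert-butyldimethylsilyloxy)methyl]-2,2-dimethyl-5-[(Z)-prop-1-enyl]-1,3-dioxolan-4-yl}-3-oxopentanoate | CC(C)(C)OC(=O)CC(=O)[C@H](C)[C@@](OC(C)(C)O1)([C@H]1/C=C\C)CO[Si](C)(C)C(C)(C)C | intermediate
11 | tert-butyl (4R)-4-{(4S,5R)-4-(hydroxymethyl)-2,2-dimethyl-5-[(Z)-prop-1-enyl]-1,3-dioxolan-4-yl}-3-oxopentanoate | CC(C)(C)OC(=O)CC(=O)[C@H](C)[C@@](OC(C)(C)O1)([C@H]1/C=C\C)CO | intermediate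
12 | tert-butyl (4R)-4-{(4R,5R)-4-formyl-2,2-dimethyl-5-[(Z)-prop-1-enyl]-1,3-dioxolan-4-yl}-3-oxopentanoate | CC(C)(C)OC(=O)CC(=O)[C@H](C)[C@@](OC(C)(C)O1)([C@H]1/C=C\C)C=O | intermediate
13 | 3-methylidenedihydrofuran-2(3H)-one (α-methylene-γ-butyrolactone) | C=C1CCOC1=O | starting material
14 | 3-bromo-3-(bromomethyl)dihydrofuran-2(3H)-one (racemic) | BrCC1(Br)CCOC1=O | intermediate
15 | 3-(bromomethyl)furan-2(5H)-one | BrCC1=CCOC1=O | intermediate
16 | 3-[(phenylsulfonyl)methyl]furan-2(5H)-one | O=C1OCC=C1CS(=O)(=O)c1ccccc1 | intermediate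
17 | triisopropyl({3-[(phenylsulfonyl)methyl]furan-2-yl}oxy)silane | CC(C)[Si](C(C)C)(C(C)C)Oc1occc1CS(=O)(=O)c1ccccc1 | intermediate
18 | tert-butyl (4R)-4-{(4S,5R)-4-[(S)-hydroxy{(2R)-5-oxo-4-[(phenylsulfonyl)methyl]-2,5-dihydrofuran-2-yl}methyl]-2,2-dimethyl-5-[(Z)-prop-1-enyl]-1,3-dioxolan-4-yl}-3-oxopentanoate | CC(C)(C)OC(=O)CC(=O)[C@H](C)[C@@](OC(C)(C)O1)([C@H]1/C=C\C)[C@@H](O)[C@@H]2OC(=O)C(CS(=O)(=O)c3ccccc3)=C2 | intermediate
19 | tert-butyl (4R)-4-{(4R,5R)-2,2-dimethyl-4-[(S)-(3-methylbutanoyloxy){(2R)-5-oxo-4-[(phenylsulfonyl)methyl]-2,5-dihydrofuran-2-yl}methyl]-5-[(Z)-prop-1-enyl]-1,3-dioxolan-4-yl}-3-oxopentanoate | CC(C)(C)OC(=O)CC(=O)[C@H](C)[C@@](OC(C)(C)O1)([C@H]1/C=C\C)[C@@H](OC(=O)CC(C)C)[C@@H]2OC(=O)C(CS(=O)(=O)c3ccccc3)=C2 | intermediate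
20 | O7,O1′-isopropylidene acetal of tert-butyl (3aS,6R,7R,8S,8aR)-7-hydroxy-7-[(1R,2Z)-1-hydroxybut-2-enyl]-6-methyl-3-methylidene-8-(3-methylbutanoyloxy)-2,5-dioxooctahydro-2H-cyclohepta[b]furan-4-carboxylate (epimers at the ester-bearing carbon) | C=C1C(=O)O[C@@H]2[C@H]1C(C(=O)OC(C)(C)C)C(=O)[C@H](C)[C@@](OC(C)(C)O3)([C@H]3/C=C\C)[C@H]2OC(=O)CC(C)C | intermediate
21 | (3aS,6R,7R,8S,8aR)-7-hydroxy-7-[(1R,2Z)-1-hydroxybut-2-enyl]-6-methyl-3-methylidene-8-(3-methylbutanoyloxy)-2,5-dioxooctahydro-2H-cyclohepta[b]furan-4-carboxylic acid (epimers at the carboxyl-bearing carbon) | C=C1C(=O)O[C@@H]2[C@H]1C(C(=O)O)C(=O)[C@H](C)[C@@](O)([C@H](O)/C=C\C)[C@H]2OC(=O)CC(C)C | intermediate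
22 | (3aS,6R,7R,8S,8aR)-7-hydroxy-7-[(1R,2Z)-1-hydroxybut-2-enyl]-6-methyl-3-methylidene-2,5-dioxooctahydro-2H-cyclohepta[b]furan-8-yl 3-methylbutanoate | C=C1C(=O)O[C@@H]2[C@H]1CC(=O)[C@H](C)[C@@](O)([C@H](O)/C=C\C)[C@H]2OC(=O)CC(C)C | intermediate
23 | (3aS,6R,7S,8S,8aR)-7-[(2Z)-but-2-enoyl]-7-hydroxy-6-methyl-3-methylidene-2,5-dioxooctahydro-2H-cyclohepta[b]furan-8-yl 3-methylbutanoate | C=C1C(=O)O[C@@H]2[C@H]1CC(=O)[C@H](C)[C@@](O)(C(=O)/C=C\C)[C@H]2OC(=O)CC(C)C | target

Total step count: 17. Longest linear sequence: 14 steps (1 → 23 through steps 1–9 and 13–17; steps 10–12 make the furan partner 17).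

Steps most likely to fail

Step 15 (key step). Proton transfer from the butenolide γ-position (C6–H) may compete with ring closure; the furanolate so formed can lose the neighbouring C5 acyloxy group by β-elimination (γ-ylidenebutenolide) or reprotonate with loss of configuration at C6. Slow seven-membered closure also leaves room for intermolecular addition. The fallback sets out from 18 and comes back at 20, and it inverts the order of acylation and cyclisation. Alcohol 18, whose C5 substituent is a hydroxyl and therefore no leaving group, is cyclised with K2CO3 in MeCN to the hydroxy bicyclic β-keto ester, the 8-hydroxy analogue of 20 (F1). F1 is no longer a butenolide and is then esterified with 3-methylbutanoic anhydride and DMAP to give 20.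

Step 13. The formyl group sits on a fully substituted carbon, so facial selectivity may be poor and the C5-epimeric series may form, together with erosion of the threo preference. The fallback sets out from 12 and 17 and comes back at 18. It moves the source of stereocontrol from the substrate to the reagent: the two partners are united under an enantiopure bis(oxazoline) complex of Cu(OTf)2, which binds the α-alkoxy aldehyde as a chelate and dictates the face attacked; the ligand antipode is chosen to match. No new compound arises (F0).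

Step 4. The lactolate may be over-reduced to the diol before the alkenyllithium is added, the aldehyde may be released incompletely from the aluminium lactolate, and the alkenyllithium may partly lose its Z geometry. The fallback sets out from 5 and comes back at 7. Lactone 5 is reduced with i-Bu2AlH and lactol 6 is isolated. Addition of 1-propynyllithium to 6 gives the alkynyl triol (2S,3S,4R)-3-[(tert-butyldimethylsilyloxy)methyl]-2-methylhept-5-yne-1,3,4-triol (F2). Semi-hydrogenation of F2 over Pd/CaCO3 poisoned with Pb(OAc)2 (quinoline, H2) then fixes the Z alkene and gives 7.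

Further compounds

F1 | step 15 | O7,O1′-isopropylidene acetal of tert-butyl (3aS,6R,7S,8S,8aR)-7,8-dihydroxy-7-[(1R,2Z)-1-hydroxybut-2-enyl]-6-methyl-3-methylidene-2,5-dioxooctahydro-2H-cyclohepta[b]furan-4-carboxylate (8-hydroxy analogue of 20; epimers at the ester-bearing carbon) | C=C1C(=O)O[C@@H]2[C@H]1C(C(=O)OC(C)(C)C)C(=O)[C@H](C)[C@@](OC(C)(C)O3)([C@H]3/C=C\C)[C@H]2O
F0 | step 13 | none | none
F2 | step 4 | (2S,3S,4R)-3-[(tert-butyldimethylsilyloxy)methyl]-2-methylhept-5-yne-1,3,4-triol | OC[C@H](C)[C@@](O)([C@H](O)C#CC)CO[Si](C)(C)C(C)(C)C
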